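The easy step came first. I took Wednesday's last reading, 6.3% of L and 19.7% of X, counted one G used for each, and divided [L] by the [E][G] left. That gave 0.217 L mol⁻¹. I called this reading of [L]/([E][G]) the level quotient. L over the L that the quotient allows I called the fill, and I took a fill of one, the zero of my scale, to mean that L stands level with E and G (a pre-equilibrium).

| setting | Sunday's | Wednesday's | flask |
|---|---|---|---|
| E | 0.80 M (in portions, 2) | 0.80 M (in portions, 2) | 0.80 M (in portions, 2) |
| G | 1.5 equiv | 0.75 equiv | 1.50 equiv |
| remark | the very flask that is asked about, followed so far; portions every 6.0 min | run made earlier; portions every 6.0 min | the portions of E follow each other after 6.0 min, the first at the start |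
| time |  |  | 25 min |

| run | time / min | L / % | X / % |
|---|---|---|---|
| Sunday's | 0.417 | 1.1 | 0.7 |
| Sunday's | 1.33 | 4.0 | 2.5 |
| Sunday's | 2.50 | 6.1 | 4.1 |
| Sunday's | 4.00 | 6.8 | 6.2 |
| Sunday's | 5.00 | 7.8 | 6.6 |
| Wednesday's | 2.00 | 2.9 | 2.1 |
| Wednesday's | 6.00 | 4.5 | 4.3 |
| Wednesday's | 12.0 | 8.1 | 11.5 |
| Wednesday's | 20.0 | 6.4 | 17.2 |
| Wednesday's | 25.0 | 6.3 | 19.7 |

(readings scatter by 0.3 percentage points)

- the state of affairs at 25 min: stopped, and by what, or still going (it is still moving / all of E has reacted / G has run out first / forward and back rates have come level)
- the L standing at 25 min, as a percentage of the E charged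
- the X standing at 25 min, as a percentage of the E charged

- the numbers in the tables scatter by 0.3 percentage points (one standard deviation)
- the reaction counts as stopped when no species that holds the E changes by six tenths of a point or more over the second half of the time

Sunday's flask, which you were taking over, held its first portion of E, and the fill read from its reading at 5.00 min, with the same count, was 0.930. So I expected L to climb with [E] after the second portion at 6.0 min, then sink slowly as X drew on E and G. I asked you not to stop the flask when L fell.

The forecast for 25 min read: it is still moving, with 10% of L and 34% of X, on the ground that “the first step looks reversible”. At its X and L, my level for L came to 10.3%, which rests on much the same quotient and so checks nothing.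

The flask at 25 min gave: it is still moving, with 9.54% of L and 33.0% of X.

    E + G ⇌ L (K = 0.277 L mol⁻¹, k = 0.0659 L mol⁻¹ min⁻¹)
    E + G ⇌ X (K = 1.99 L mol⁻¹, k = 0.0333 L mol⁻¹ min⁻¹)
    G → Z (k = 7.19 × 10⁻⁵ min⁻¹)
    L ⇌ Q (K = 3.10, k = 0.0519 min⁻¹)

The flask had converted 53.5% of its E, while the run with the way back from L to E + G struck out reached 77.0%, so that return was the main reason for the shortfall. Against the flask's 46.5% of E and 64.2% of its own G, the fill was 1.23. My Wednesday count had no Q in it, and this flask held 11.0% of Q.

Read at 1.0 h, the same flask had 35.0% of E and 56.4% of its G, so the quotient and that fill gave 6.31% of L. The computed L there was 6.41%.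

The runs are calculated for an exercise.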